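**Retrosynthetic overview**
1. Target ⇐ phenol desilylation ⇐ 15-membered ring closed last at the benzylic C(sp3)–C(sp2) bond by an intramolecular Pd Negishi coupling (benzylic zinc + tetrasubstituted cyclohexenyl triflate).
2. Seco-ester ⇐ aryl acid (from o-cresol) + prenyl-terminated epoxy triflate, joined by a catalyst-controlled Markovnikov bromoesterification (C–O bond and the (R)-C–Br centre).
3. Epoxy triflate ⇐ Ru cross-metathesis (vinyl → prenyl) ⇐ Shi epoxidation ⇐ enol triflate ⇐ α-methylation ⇐ Appel inversion ⇐ CBS desymmetrisation of a 2,2-disubstituted cyclohexane-1,3-dione (sets both ring stereocentres).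
4. Dione ⇐ Pd Tsuji–Trost union of 2-methylcyclohexane-1,3-dione with an (E)-allylic carbonate made by Zr-catalysed carboalumination of hex-5-en-1-yne.
5. Ring order: carbocycle (bought as the dione) → epoxide → macrolactone ring (last, by C–C coupling).

Assumption: the SMILES is taken exactly as written (one CH2 between the ring quaternary carbon and the epoxide, 15-membered lactone), and the enantiomer of the Shi ketone is treated as an available catalyst.

**Route**

Step 1
Reactants: 1 hex-5-en-1-yne
Product: 2 (2E)-3-methylhepta-2,6-dien-1-ol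
Conditions: Me3Al, Cp2ZrCl2 (20 mol %), CH2Cl2, 0 °C → rt; then n-BuLi, THF, −78 °C; (CH2O)n, −78 °C → rt
Reagents that add atoms: trimethylaluminium, C[Al](C)C (CH3); paraformaldehyde, C=O (CH2O)
Why: Negishi Zr-catalysed carboalumination adds Me–Al syn across the alkyne (Me to the internal carbon) and the alkenyl alanate is hydroxymethylated with retention, giving the E-trisubstituted allylic alcohol while the isolated terminal alkene is left alone.

Step 2
Reactants: 2 (2E)-3-methylhepta-2,6-dien-1-ol
Product: 3 methyl (2E)-3-methylhepta-2,6-dien-1-yl carbonate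
Conditions: ClCO2Me, pyridine, CH2Cl2, 0 °C
Reagents that add atoms: methyl chloroformate, COC(=O)Cl
Why: O-acylation gives the allylic carbonate, a leaving group that generates its own base (methoxide) for a neutral Tsuji–Trost reaction.

Step 3
Reactants: 4 cyclohexane-1,3-dione
Product: 5 2-methylcyclohexane-1,3-dione
Conditions: MeI, NaOH, H2O–dioxane, reflux
Reagents that add atoms: iodomethane, CI
Why: classical C-methylation of the stabilised 1,3-dione enolate.

Step 4
Reactants: 5 2-methylcyclohexane-1,3-dione; 3 methyl (2E)-3-methylhepta-2,6-dien-1-yl carbonate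
Product: 6 2-methyl-2-[(2E)-3-methylhepta-2,6-dien-1-yl]cyclohexane-1,3-dione
Conditions: Pd(PPh3)4 (3 mol %), THF, rt
Reagents that add atoms: none
Why: Tsuji–Trost allylic alkylation, in which the dione enolate attacks the unsubstituted terminus of the π-allyl Pd complex (C-alkylation, E geometry retained) to create the still-prochiral quaternary carbon.

Step 5
Reactants: 6
Product: 7 (2R,3R)-3-hydroxy-2-methyl-2-[(2E)-3-methylhepta-2,6-dien-1-yl]cyclohexan-1-one (OH cis to the dienyl chain)
Conditions: (S)-Me-CBS (30 mol %), catecholborane, toluene, −78 → −40 °C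
Reagents that add atoms: none
Why: CBS desymmetrising reduction, where the catalyst (quaternary carbon as the large group) gives the 3R carbinol and hydride enters anti to the larger side chain, so one enantiotopic carbonyl is reduced and both ring stereocentres are set; catecholborane does not hydroborate the alkenes at this temperature.

Step 6
Reactants: 7
Product: 8 (2S,3S)-3-bromo-2-methyl-2-[(2E)-3-methylhepta-2,6-dien-1-yl]cyclohexan-1-one (Br trans to the chain, cis to CH3)
Conditions: CBr4, PPh3, CH2Cl2, 0 °C → rt
Reagents that add atoms: carbon tetrabromide, BrC(Br)(Br)Br (Br)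
Why: Appel reaction, with SN2 displacement of the axially disposed alkoxyphosphonium by bromide inverting C3 to the equatorial (3S) bromide; the quaternary α-carbon rules out elimination through the enol.

Step 7
Reactants: 8
Product: 9 (2S,3S)-3-bromo-2,6-dimethyl-2-[(2E)-3-methylhepta-2,6-dien-1-yl]cyclohexan-1-one (C6 epimers)
Conditions: LDA, THF, −78 °C; MeI, −78 → −30 °C
Reagents that add atoms: iodomethane, CI
Why: enolate alkylation at the only enolisable α-carbon; the new C6 centre is destroyed in the next step, so its configuration does not matter.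

Step 8
Reactants: 9
Product: 10 (5S,6S)-5-bromo-2,6-dimethyl-6-[(2E)-3-methylhepta-2,6-dien-1-yl]cyclohex-1-en-1-yl trifluoromethanesulfonate
Conditions: KHMDS, THF, −78 °C; PhNTf2, −78 → 0 °C
Reagents that add atoms: N-phenyl-bis(trifluoromethanesulfonimide), O=S(=O)(N(c1ccccc1)S(=O)(=O)C(F)(F)F)C(F)(F)F (SO2CF3)
Why: enolate O-triflation, regiospecific because only one α-H remains, gives the tetrasubstituted enol triflate, which also masks the ring alkene as an electron-poor olefin for the next three steps.

Step 9
Reactants: 10
Product: 11 (5S,6S)-5-bromo-6-{[(2S,3S)-3-(but-3-en-1-yl)-3-methyloxiran-2-yl]methyl}-2,6-dimethylcyclohex-1-en-1-yl trifluoromethanesulfonate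
Conditions: ent-Shi ketone (L-fructose-derived, 30 mol %), Oxone, K2CO3, Bu4NHSO4, MeCN–DMM/aq. Na2B4O7 (pH 10.5), 0 °C
Reagents that add atoms: Oxone (potassium peroxymonosulfate), OOS(=O)(=O)[O-].[K+] (O)
Why: Shi epoxidation, in which the chiral dioxirane epoxidises only the electron-rich E-trisubstituted alkene (monosubstituted vinyl and enol triflate are inert) through the spiro transition state, and the L-series catalyst gives the (S,S)-epoxide.

Step 10
Reactants: 11
Product: 12 (5S,6S)-5-bromo-2,6-dimethyl-6-{[(2S,3S)-3-methyl-3-(4-methylpent-3-en-1-yl)oxiran-2-yl]methyl}cyclohex-1-en-1-yl trifluoromethanesulfonate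
Conditions: Grubbs II (5 mol %), 2-methyl-2-butene–CH2Cl2 (1:1), 40 °C
Reagents that add atoms: 2-methyl-2-butene, CC=C(C)C (C(CH3)2 replaces the terminal CH2)
Why: Ru-catalysed cross-metathesis of the terminal vinyl group with excess 2-methyl-2-butene installs the prenyl terminus only after the internal alkene has been epoxidised, so the two chain alkenes never compete.

Step 11
Reactants: 13 2-methylphenol (o-cresol)
Product: 14 4-bromo-2-methylphenol
Conditions: NBS, MeCN, 0 °C
Reagents that add atoms: N-bromosuccinimide, O=C1CCC(=O)N1Br (Br)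
Why: electrophilic aromatic bromination para to the hydroxyl.

Step 12
Reactants: 14
Product: 15 (4-bromo-2-methylphenoxy)triisopropylsilane
Conditions: TIPSCl, imidazole, DMF, rt
Reagents that add atoms: chlorotriisopropylsilane, CC(C)[Si](Cl)(C(C)C)C(C)C
Why: phenol silylation; the TIPS ether survives organolithium, radical, acidic and organozinc steps and is removed by fluoride at the end.

Step 13
Reactants: 15
Product: 16 tert-butyl 3-methyl-4-[(triisopropylsilyl)oxy]benzoate
Conditions: n-BuLi, THF, −78 °C; then cannulate into Boc2O, THF, −78 °C → rt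
Reagents that add atoms: di-tert-butyl dicarbonate, CC(C)(C)OC(=O)OC(=O)OC(C)(C)C (CO2tBu)
Why: Br–Li exchange and acylation of the aryllithium put the carboxyl carbon para to oxygen as an acid-labile ester.

Step 14
Reactants: 16
Product: 17 tert-butyl 3-(bromomethyl)-4-[(triisopropylsilyl)oxy]benzoate
Conditions: NBS, AIBN (cat.), PhCF3, 85 °C
Reagents that add atoms: N-bromosuccinimide, O=C1CCC(=O)N1Br (Br)
Why: Wohl–Ziegler benzylic bromination; the ester deactivates the ring toward electrophilic bromination.

Step 15
Reactants: 17
Product: 18 tert-butyl 3-(chloromethyl)-4-[(triisopropylsilyl)oxy]benzoate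
Conditions: LiCl (excess), DMF, rt
Reagents that add atoms: lithium chloride, [Li+].[Cl-] (Cl)
Why: SN2 halide exchange to the benzylic chloride, which does not alkylate the amine catalyst in step 17 and gives clean zinc insertion with little Wurtz coupling in step 18.

Step 16
Reactants: 18
Product: 19 3-(chloromethyl)-4-[(triisopropylsilyl)oxy]benzoic acid
Conditions: TFA–CH2Cl2 (1:4), 0 °C → rt
Reagents that add atoms: none
Why: acidolysis of the tert-butyl ester; aryl TIPS ether and benzylic chloride are stable to TFA.

Step 17
Reactants: 12; 19 3-(chloromethyl)-4-[(triisopropylsilyl)oxy]benzoic acid (1.5 equiv)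
Product: 20 (3R)-3-bromo-5-[(2S,3S)-3-{[(1S,6S)-6-bromo-1,3-dimethyl-2-(trifluoromethanesulfonyloxy)cyclohex-2-en-1-yl]methyl}-2-methyloxiran-2-yl]-2-methylpentan-2-yl 3-(chloromethyl)-4-[(triisopropylsilyl)oxy]benzoate
Conditions: NBS (1.2 equiv), (DHQ)2PHAL or (DHQD)2PHAL (10 mol %, the one of appropriate handedness), PhMe–CHCl3 (1:1), −40 °C, dark
Reagents that add atoms: N-bromosuccinimide, O=C1CCC(=O)N1Br (Br)
Why: Proposed new method: catalyst-controlled intermolecular bromoesterification of an isolated acyclic prenyl terminus, in which the quinuclidinium carboxylate ion pair of the bis-cinchona catalyst binds NBS and delivers Br+ and ArCO2− anti across the alkene in a concerted (nucleophile-assisted) step inside the phthalazine cleft, the carboxylate opening at the tertiary carbon (Markovnikov) so Br ends on the CH carbon as the (R) centre; the route is written for the catalyst pseudo-enantiomer that is found to give this configuration. The closest known reaction type is cinchona-catalysed asymmetric bromolactonisation and intermolecular bromoesterification of cyclic or activated alkenes; it has not been shown for unactivated acyclic trisubstituted alkenes or next to a remote epoxide. The enol triflate is too electron-poor to react, and ion-paired carboxylate capture in a non-polar medium should outrun epoxide participation.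

Step 18
Reactants: 20
Product: 21 the phenol O-triisopropylsilyl ether of the target macrolide
Conditions: Zn dust (activated), LiCl, THF, 25 °C; then syringe-pump addition to Pd(OAc)2 (10 mol %), SPhos (20 mol %), THF (2 mM), 40 °C
Reagents that add atoms: none
Why: intramolecular Negishi coupling, with LiCl-mediated zinc insertion selective for the benzylic C–Cl over the two hindered secondary C–Br bonds and Pd(0) adding only to the C(sp2)–OTf bond, so reductive elimination forms the benzylic C–C bond and the 15-membered ring under pseudo-high dilution without touching any stereocentre.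

Step 19
Reactants: 21
Product: 22 target, CID 46880797
Conditions: TBAF, AcOH, THF, 0 °C
Reagents that add atoms: none
Why: fluoride desilylation of the aryl silyl ether, buffered with acetic acid so the phenoxide does not open the epoxide or eliminate HBr.

**Compound list**
1 | hex-5-en-1-yne | C#CCCC=C | starting material
2 | (2E)-3-methylhepta-2,6-dien-1-ol | C=CCC/C(C)=C/CO | intermediate
3 | methyl (2E)-3-methylhepta-2,6-dien-1-yl carbonate | C=CCC/C(C)=C/COC(=O)OC | intermediate
4 | cyclohexane-1,3-dione | O=C1CCCC(=O)C1 | starting material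
5 | 2-methylcyclohexane-1,3-dione | CC1C(=O)CCCC1=O | intermediate
6 | 2-methyl-2-[(2E)-3-methylhepta-2,6-dien-1-yl]cyclohexane-1,3-dione | C=CCC/C(C)=C/CC1(C)C(=O)CCCC1=O | intermediate
7 | (2R,3R)-3-hydroxy-2-methyl-2-[(2E)-3-methylhepta-2,6-dien-1-yl]cyclohexan-1-one | C=CCC/C(C)=C/C[C@]1(C)[C@H](O)CCCC1=O | intermediate
8 | (2S,3S)-3-bromo-2-methyl-2-[(2E)-3-methylhepta-2,6-dien-1-yl]cyclohexan-1-one | C=CCC/C(C)=C/C[C@]1(C)[C@@H](Br)CCCC1=O | intermediate
9 | (2S,3S)-3-bromo-2,6-dimethyl-2-[(2E)-3-methylhepta-2,6-dien-1-yl]cyclohexan-1-one (C6 epimers) | C=CCC/C(C)=C/C[C@]1(C)[C@@H](Br)CCC(C)C1=O | intermediate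
10 | (5S,6S)-5-bromo-2,6-dimethyl-6-[(2E)-3-methylhepta-2,6-dien-1-yl]cyclohex-1-en-1-yl trifluoromethanesulfonate | C=CCC/C(C)=C/C[C@]1(C)[C@@H](Br)CCC(C)=C1OS(=O)(=O)C(F)(F)F | intermediate
11 | (5S,6S)-5-bromo-6-{[(2S,3S)-3-(but-3-en-1-yl)-3-methyloxiran-2-yl]methyl}-2,6-dimethylcyclohex-1-en-1-yl trifluoromethanesulfonate | C=CCC[C@]1(C)O[C@H]1C[C@]2(C)[C@@H](Br)CCC(C)=C2OS(=O)(=O)C(F)(F)F | intermediate
12 | (5S,6S)-5-bromo-2,6-dimethyl-6-{[(2S,3S)-3-methyl-3-(4-methylpent-3-en-1-yl)oxiran-2-yl]methyl}cyclohex-1-en-1-yl trifluoromethanesulfonate | CC(C)=CCC[C@]1(C)O[C@H]1C[C@]2(C)[C@@H](Br)CCC(C)=C2OS(=O)(=O)C(F)(F)F | intermediate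
13 | 2-methylphenol (o-cresol) | Cc1ccccc1O | starting material
14 | 4-bromo-2-methylphenol | Cc1cc(Br)ccc1O | intermediate
15 | (4-bromo-2-methylphenoxy)triisopropylsilane | Cc1cc(Br)ccc1O[Si](C(C)C)(C(C)C)C(C)C | intermediate
16 | tert-butyl 3-methyl-4-[(triisopropylsilyl)oxy]benzoate | Cc1cc(ccc1O[Si](C(C)C)(C(C)C)C(C)C)C(=O)OC(C)(C)C | intermediate
17 | tert-butyl 3-(bromomethyl)-4-[(triisopropylsilyl)oxy]benzoate | BrCc1cc(ccc1O[Si](C(C)C)(C(C)C)C(C)C)C(=O)OC(C)(C)C | intermediate
18 | tert-butyl 3-(chloromethyl)-4-[(triisopropylsilyl)oxy]benzoate | ClCc1cc(ccc1O[Si](C(C)C)(C(C)C)C(C)C)C(=O)OC(C)(C)C | intermediate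
19 | 3-(chloromethyl)-4-[(triisopropylsilyl)oxy]benzoic acid | ClCc1cc(ccc1O[Si](C(C)C)(C(C)C)C(C)C)C(=O)O | intermediate
20 | seco bromo ester (name in step 17) | ClCc1cc(ccc1O[Si](C(C)C)(C(C)C)C(C)C)C(=O)OC(C)(C)[C@H](Br)CC[C@]2(C)O[C@H]2C[C@]3(C)[C@@H](Br)CCC(C)=C3OS(=O)(=O)C(F)(F)F | intermediate
21 | O-TIPS ether of the target macrolide | CC1=C2Cc3cc(ccc3O[Si](C(C)C)(C(C)C)C(C)C)C(=O)OC(C)(C)[C@H](Br)CC[C@]3(C)O[C@H]3C[C@]2(C)[C@@H](Br)CC1 | intermediate
22 | CID 46880797 | CC1=C2Cc3cc(ccc3O)C(=O)OC(C)(C)[C@H](Br)CC[C@]3(C)O[C@H]3C[C@]2(C)[C@@H](Br)CC1 | target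

**Step count**
Total steps: 19. Longest linear sequence: 12 (steps 1, 2, 4–10, 17, 18, 19), which is 63 % of the total.

**Three steps most likely to fail**
- **Step 17 (proposed new bromoesterification).** Risks are low selectivity at C–Br and competing epoxide participation. Fallback with known chemistry: drop catalyst control and run the ordinary NBS/carboxylic acid bromoesterification, then separate the two C–Br epimers of 20 (or 21) by chromatography; they are diastereomers because of the four existing stereocentres. The unwanted epimer can be returned to alkene 12 by Zn-mediated reductive β-elimination.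
- **Step 6 (Appel inversion at a carbinol next to a quaternary carbon).** Risks are elimination or rearrangement. Fallback: avoid SN2 altogether and build the bromocyclohexane by bromonium-initiated cation–olefin cyclisation (BDSB-type reagent) of an acyclic (E)-trisubstituted alkene with a β-keto ester terminator. Br and the new C–C bond add anti, giving the same trans Br/side-chain relationship directly; absolute control then needs a chiral halonium promoter or resolution.
- **Step 18 (Zn insertion and Negishi macrocyclisation).** Risks are zinc attack on the β-bromo ester and oligomerisation. Fallback: reverse the order of the two unions. Couple the benzylic zinc chloride of an allyl-ester analogue of 18 with triflate 12 intermolecularly, remove the allyl ester with Pd(0), and close the ring at the C–O bond by intramolecular bromolactonisation.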